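**Plan**
1. Cuts: (a) the bond from azepinone C4 to the imidazole ring carbon, together with the C4=C5 unsaturation (gives 2-aminoimidazole plus a C4-cation/C5-bromide equivalent of the bicycle); (b) the C3a–C4 bond (pyrrole C3 plus a masked aldehyde); (c) the N7–C8 amide bond.
2. Forward: the 4,5-dibromopyrrole is made first, the acetal chain is attached as the amide, the seven-membered ring is closed by acid cyclodehydration to the C4=C5 alkene, the alkene is armed by bromo-methoxylation, and unprotected 2-aminoimidazole is joined last with loss of MeOH and HBr.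
3. Enabling feature: C4 sits on pyrrole C3a, so a C4 cation is an azafulvenium ion (charge relayed through C3a=C8a to N1); the free ring carbon of 2-aminoimidazole is the β-carbon of a cyclic ene-guanidine and stays C-nucleophilic in strong acid.
4. The C5 bromine is a temporary helper: it supplies the extra oxidation level and leaves as HBr, giving the alkene conjugated with both heterocycles.
5. Stereochemistry: the target has no stereocentre; the racemic C4/C5 centres of the intermediates are erased in the last step. No protecting group is used.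

Key step: step 5

Remark: the target SMILES has no stereocentre and only an endocyclic ring alkene, so the compound is achiral and needs no absolute stereocontrol; it is isolated as the free base. Ring numbering used throughout: N1, C2, C3, C3a, C4, C5, C6, N7, C8, C8a.

**Step 1**
Reactants: 1 2-(trichloroacetyl)pyrrole
Product: 2 4,5-dibromo-2-(trichloroacetyl)pyrrole
Conditions: Br2 (2.1 equiv), AcOH, rt
Reagents that add atoms: bromine, BrBr
Why: Electrophilic aromatic bromination, in which the 2-acyl group sends the first bromine to C4 and the second to the remaining α-position C5, leaving the deactivated C3–H free for the later ring closure.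

**Step 2**
Reactants: 2 4,5-dibromo-2-(trichloroacetyl)pyrrole; 3 3,3-diethoxypropan-1-amine
Product: 4 4,5-dibromo-N-(3,3-diethoxypropyl)-1H-pyrrole-2-carboxamide
Conditions: 3 (1.1 equiv), Et3N, MeCN, rt
Reagents that add atoms: none
Why: Haloform-type acyl substitution, in which the amine adds to the trichloromethyl ketone and trichloromethanide leaves as chloroform; the acetal is untouched under these non-acidic conditions.

**Step 3**
Reactants: 4 4,5-dibromo-N-(3,3-diethoxypropyl)-1H-pyrrole-2-carboxamide
Product: 6 2,3-dibromo-6,7-dihydro-1H-pyrrolo[2,3-c]azepin-8-one, via (±)-2,3-dibromo-4-ethoxy-4,5,6,7-tetrahydro-1H-pyrrolo[2,3-c]azepin-8-one 5 (not isolated)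
Conditions: MeSO3H (neat, ca. 0.1 M), rt to 45 °C; ice, aq. NaHCO3
Reagents that add atoms: none
Why: Intramolecular Friedel–Crafts (Pictet–Spengler-like) alkylation, in which the acetal ionises to an oxocarbenium ion that the only free pyrrole carbon attacks (7-exo-trig at the oxocarbenium carbon), after which the C4 ether ionises and E1 loss of the C5 proton should give the pyrrole-conjugated alkene.

**Step 4**
Reactants: 6 2,3-dibromo-6,7-dihydro-1H-pyrrolo[2,3-c]azepin-8-one
Product: 7 (±)-trans-2,3,5-tribromo-4-methoxy-4,5,6,7-tetrahydro-1H-pyrrolo[2,3-c]azepin-8-one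
Conditions: NBS (1.05 equiv), MeOH–THF, 0 °C to rt, dark
Reagents that add atoms: N-bromosuccinimide, O=C1CCC(=O)N1Br; methanol, CO
Why: Alkene bromo-methoxylation (co-halogenation), in which Br+ adds to C5 because only the C4 cation is pyrrole-stabilised and methanol opens the bromonium ion anti at C4; the trans relationship is immaterial since both centres are erased in step 5.

**Step 5**
Reactants: 7 (±)-trans-2,3,5-tribromo-4-methoxy-4,5,6,7-tetrahydro-1H-pyrrolo[2,3-c]azepin-8-one; 8 2-aminoimidazole hemisulfate
Product: 11 stevensine, via (±)-5-bromo azafulvenium methanesulfonate 9 (not isolated), via (±)-trans-5-bromohymenin 10 (not isolated)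
Conditions: 8 (2 equiv of aminoimidazole), MeSO3H (neat), rt, then 60 °C; aq. NH3 to pH 9
Reagents that add atoms: none
Why: In neat MeSO3H the C4 methoxy group of 7 should ionise to cation 9 (C4 charge delocalised over C3a=C8a onto N1 and bridged by the C5 bromine), and the free ring carbon of 2-aminoimidazole should add at C4 to give 10, a Friedel–Crafts-type SN1 heteroarylation. The closest known reaction type is the capture of pyrroloazepinone azafulvenium ions by 2-aminoimidazole in this acid. On warming, 10 should tautomerise to its exocyclic C4=C(imidazole) alkylidene form, ionise the now allylic C5 bromide and re-aromatise the imidazole, a net 1,4-loss of HBr that gives the C4=C5 alkene conjugated with both rings as the thermodynamic sink. No ring is closed and no stereocentre survives, so the configuration of 7 and 10 does not matter. The step needs attack at C4 rather than C5, which is secured because only the C4 cation is pyrrole-stabilised. It also needs C- rather than N-alkylation, secured because N-adducts re-ionise under the reversible acidic conditions; the pyrrole is protected from substitution because C2 and C3 are blocked and bromide is the only halide present.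

**Compound list**
1 | 2-(trichloroacetyl)pyrrole [2,2,2-trichloro-1-(1H-pyrrol-2-yl)ethanone] | O=C(c1ccc[nH]1)C(Cl)(Cl)Cl | starting material
2 | 4,5-dibromo-2-(trichloroacetyl)pyrrole | O=C(c1cc(Br)c(Br)[nH]1)C(Cl)(Cl)Cl | intermediate
3 | 3,3-diethoxypropan-1-amine | NCCC(OCC)OCC | starting material
4 | 4,5-dibromo-N-(3,3-diethoxypropyl)-1H-pyrrole-2-carboxamide | CCOC(CCNC(=O)c1cc(Br)c(Br)[nH]1)OCC | intermediate
5 | (±)-2,3-dibromo-4-ethoxy-4,5,6,7-tetrahydro-1H-pyrrolo[2,3-c]azepin-8-one (racemate, not isolated) | CCOC1CCNC(=O)c2[nH]c(Br)c(Br)c21 | intermediate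
6 | 2,3-dibromo-6,7-dihydro-1H-pyrrolo[2,3-c]azepin-8-one (C4=C5 alkene) | O=C1NCC=Cc2c(Br)c(Br)[nH]c21 | intermediate
7 | (±)-trans-2,3,5-tribromo-4-methoxy-4,5,6,7-tetrahydro-1H-pyrrolo[2,3-c]azepin-8-one (racemate, 4R*,5R*; one enantiomer drawn) | CO[C@@H]1[C@@H](Br)CNC(=O)c2[nH]c(Br)c(Br)c21 | intermediate
8 | 2-aminoimidazole hemisulfate (two 2-amino-1H-imidazole per H2SO4) | Nc1ncc[nH]1.Nc1ncc[nH]1.OS(=O)(=O)O | starting material
9 | (±)-5-bromo azafulvenium methanesulfonate: 2,3,5-tribromo-8-oxo-5,6,7,8-tetrahydropyrrolo[2,3-c]azepin-4-ylium, drawn as its N1-iminium form (racemate, not isolated) | O=C1NCC(Br)C=C2C(Br)=C(Br)[NH+]=C12.CS(=O)(=O)[O-] | intermediate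
10 | (±)-trans-5-bromohymenin: 4-(2-amino-1H-imidazol-5-yl)-2,3,5-tribromo-4,5,6,7-tetrahydro-1H-pyrrolo[2,3-c]azepin-8-one (racemate, 4R*,5R*; one enantiomer drawn; not isolated) | Nc1ncc([C@@H]2[C@@H](Br)CNC(=O)c3[nH]c(Br)c(Br)c32)[nH]1 | intermediate
11 | stevensine: 4-(2-amino-1H-imidazol-5-yl)-2,3-dibromo-6,7-dihydro-1H-pyrrolo[2,3-c]azepin-8-one | Nc1ncc(C2=CCNC(=O)c3[nH]c(Br)c(Br)c32)[nH]1 | target

**Count**
Total steps: 5. Longest linear sequence: 5 steps (1 to 11); 3 and 8 are bought.

**Steps most likely to fail**

Step 5. The aminoimidazole may attack the C5 bromine instead of C4 (transfer of Br+ that returns the alkene), the loss of HBr may stall or go towards the C5=C6 enamide, and the pyrrole bromines may be lost by protodebromination on heating in acid. The fallback separates bond formation from oxidation and sets out from 6. Alkene 6 and 8 in MeSO3H at rt should give, by C5 protonation and capture of the parent azafulvenium ion at C4, (±)-hymenin F1. Br2 (1 equiv) in CF3CO2H should brominate the free imidazole carbon to give (±)-5'-bromohymenin F2. Heating F2 in MeSO3H at 90 °C in a sealed tube should move it to the exocyclic alkylidene tautomer, from which bromide leaves and HBr is lost, and the sequence comes back to the route at 11.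

Step 3. In neat acid the alkene may oligomerise through its own azafulvenium ion, the reaction may stop at the 4-ethoxy or 4-hydroxy stage, or the bromines may migrate. The fallback builds the ring by acylation and sets out from 1. Compound 1 and β-alanine (aq. NaOH, MeCN) should give N-(1H-pyrrole-2-carbonyl)-β-alanine F3. Polyphosphoric acid at 100 °C should close the ring by intramolecular Friedel–Crafts acylation at pyrrole C3 to give aldisine F4. NBS (2 equiv, THF) should fill both free pyrrole positions to give 2,3-dibromoaldisine F5. NaBH4 (MeOH, 0 °C) should reduce the C4 ketone to (±)-2,3-dibromo-4-hydroxy-4,5,6,7-tetrahydro-1H-pyrrolo[2,3-c]azepin-8-one F6. Catalytic TsOH in hot, dilute dioxane should dehydrate F6, and the sequence comes back to the route at 6.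

Step 4. The bromo-ether may ionise during isolation with loss of methanol or HBr, or bromination may go to nitrogen or the allylic C6 position. The fallback carries the helper bromine on an sp2 carbon and sets out from 6. Br2 (1.0 equiv, CH2Cl2–AcOH, 0 °C) should give (±)-trans-2,3,4,5-tetrabromo-4,5,6,7-tetrahydro-1H-pyrrolo[2,3-c]azepin-8-one F7. Et3N should then remove HBr by ionisation at C4 and loss of the C5 proton to give the stable vinyl bromide 2,3,5-tribromo-6,7-dihydro-1H-pyrrolo[2,3-c]azepin-8-one F8. In MeSO3H with 8, protonation of F8 at C5 should regenerate the same cation, so the sequence comes back to the route at 9 and continues to 11 as in step 5.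

**Further compounds**
F1 | step 5 | (±)-hymenin: 4-(2-amino-1H-imidazol-5-yl)-2,3-dibromo-4,5,6,7-tetrahydro-1H-pyrrolo[2,3-c]azepin-8-one (racemate) | Nc1ncc(C2CCNC(=O)c3[nH]c(Br)c(Br)c32)[nH]1
F2 | step 5 | (±)-5'-bromohymenin: 4-(2-amino-4-bromo-1H-imidazol-5-yl)-2,3-dibromo-4,5,6,7-tetrahydro-1H-pyrrolo[2,3-c]azepin-8-one (racemate) | Nc1nc(Br)c(C2CCNC(=O)c3[nH]c(Br)c(Br)c32)[nH]1
F3 | step 3 | N-(1H-pyrrole-2-carbonyl)-β-alanine | OC(=O)CCNC(=O)c1ccc[nH]1
F4 | step 3 | aldisine: 6,7-dihydro-1H,5H-pyrrolo[2,3-c]azepine-4,8-dione | O=C1CCNC(=O)c2[nH]ccc21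
F5 | step 3 | 2,3-dibromoaldisine | O=C1CCNC(=O)c2[nH]c(Br)c(Br)c21
F6 | step 3 | (±)-2,3-dibromo-4-hydroxy-4,5,6,7-tetrahydro-1H-pyrrolo[2,3-c]azepin-8-one (racemate) | OC1CCNC(=O)c2[nH]c(Br)c(Br)c21
F7 | step 4 | (±)-trans-2,3,4,5-tetrabromo-4,5,6,7-tetrahydro-1H-pyrrolo[2,3-c]azepin-8-one (racemate; one enantiomer drawn) | Br[C@@H]1[C@@H](Br)CNC(=O)c2[nH]c(Br)c(Br)c21
F8 | step 4 | 2,3,5-tribromo-6,7-dihydro-1H-pyrrolo[2,3-c]azepin-8-one | BrC1=Cc2c(Br)c(Br)[nH]c2C(=O)NC1
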